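The constants of this flask were hidden from me, so I began not from rates but from a count of what the scavenger has to take up.

common to all: substrate 0.050 M
- alder: reagent 0.10 M; scavenger 0.093 M; run made earlier
- oak: reagent 0.10 M; scavenger 0.20 M; run made earlier
- delta: reagent 0.100 M; scavenger 0.0750 M; time 10 d
- alpha: reagent 0.100 M; scavenger 0.0980 M; time 10 d
- zeta: reagent 0.100 M; scavenger 0.130 M; time 10 d

| run | time / d | substrate / % | first product / % |
|---|---|---|---|
| alder | 0.833 | 67.1 | 18.9 |
| alder | 1.25 | 58.9 | 25.6 |
| alder | 1.67 | 53.5 | 31.9 |
| alder | 3.00 | 40.1 | 45.0 |
| alder | 4.00 | 33.9 | 52.5 |
| alder | 6.00 | 22.7 | 63.3 |
| alder | 10.0 | 11.3 | 73.0 |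
| oak | 0.833 | 71.1 | 19.8 |
| oak | 1.25 | 62.9 | 26.8 |
| oak | 1.67 | 57.0 | 32.5 |
| oak | 3.00 | 41.7 | 46.7 |
| oak | 4.00 | 33.7 | 54.6 |
| oak | 6.00 | 22.1 | 64.4 |
| oak | 10.0 | 9.8 | 74.2 |

(scatter of a reading: 0.5 percentage points)

- for released group the idle adduct is counted in
- on the list of suspects stand: substrate + reagent -> first product + released group; substrate + reagent -> other mono adduct + released group; reagent + first product -> bis adduct + released group; reagent + other mono adduct -> bis adduct + released group; substrate + released group <-> idle adduct; scavenger + released group -> scavenged by-product

* part of the substrate that has reacted at the end, delta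
* part of the substrate that has reacted at the end, alpha
* part of the substrate that has reacted at the end, zeta
* what raising the concentration of scavenger from its lowest to its highest value here does to the part of the substrate that has reacted (changes below 5 percentage points count as none) (it falls / no change / it rises)

I turned the question round. Alder and oak, with scavenger at 0.093 M and 0.20 M, ended 1.5 percentage points apart in substrate, less than the margin. So I looked for the opposite outcome where the scavenger falls short of the released group, which each step of substrate or mono adduct with reagent frees. On the first round, I counted one released group for each substrate gone in the alder readings, 0.0444 M in all. I then put that answer back in: the 15.7% of the charge that had reacted but was not first product may have gone on to bis adduct, releasing a second group, so the demand came to at most 0.0522 M. Taking alder's demand for delta too, I divided delta's scavenger charge, the lowest, by it and got 1.44. This is the scavenger cover, the charge of scavenger over the released group made by the end. The shortfall I was looking for means a cover under one, and delta stood above that, so I took delta's scavenger to be in excess and not the limiting reagent. I expected no change, with all three flasks near alder's 88.7% reacted.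

The forecast gave 87.3%, 88.9% and 89.6%, and no change: “So scavenger has only a weak effect on end conversion.”

Delta, alpha and zeta gave 88.0%, 88.4% and 88.7%, so the answer is no change: from the lowest scavenger to the highest the part reacted moved by 0.7 points.

    substrate + reagent → first product + released group (k = 3.50 × 10⁻⁵ /M/s)
    substrate + reagent → other mono adduct + released group (k = 5.90 × 10⁻⁶ /M/s)
    reagent + first product → bis adduct + released group (k = 6.90 × 10⁻⁷ /M/s)
    reagent + other mono adduct → bis adduct + released group (k = 4.10 × 10⁻⁵ /M/s)
    substrate + released group ⇌ idle adduct, settled at all times (K = 1500 /M)
    scavenger + released group → scavenged by-product (k = 0.0120 /M/s)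

By 10.0 d delta held 0.0484 M of scavenged by-product, a cover of 1.55 on what was really taken up, with 35% of its scavenger left. The neighbouring flask is delta with 0.030 M of substrate. The same count on its end gives a demand of at most 0.0325 M and a cover of 2.30. That flask reacted 92.5% of its substrate, held 0.0315 M of by-product and kept 58% of its scavenger.

The numbers in the tables stem from a simulated flask with constants of no real substance, noise included.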